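The rate constants are invented.

The vessel starts with two solids, J and E, stirred in a solution of G. J dissolves to Q and E dissolves to X. Each X then meets either Q, giving Q.X, or G, giving X.G, and Q.X above its solubility crystallises as Z.

J 0.050 M; E 0.0600 M; G 0.0500 M; time 4.0 h

- how much Q.X and Z together there is at 4.0 h, in percent of the J charged
- concentration of Q in solution at 25 min, in percent of saturation
- the change that raises the amount of Q.X and Z together at 4.0 h, in percent of the J charged most ("none" if none brings more than 2 percentage points) (Thursday's / Tuesday's / Wednesday's / Sunday's / none)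
- amount of Q.X and Z together at 4.0 h, in percent of the J charged, after Tuesday's

- amounts and yields of Q.X count Z too
- given per volume of solution although it is solid: J, Z, E
- at the start none of J is in solution
- at the start none of E is in solution
- Q means what is dissolved; the solid is not counted in it
- run time (flask): 4.0 h

- Thursday's: doubling the dissolution coefficient of step 4, all else as stated
- Tuesday's: doubling the solubility in step 5, all else as stated
- Wednesday's: doubling the dissolution coefficient of step 3, all else as stated
- Sunday's: doubling the solubility in step 4, all else as stated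

    Q + X → Q.X (k1 = 0.53 L mol⁻¹ min⁻¹)
    X + G → X.G (k2 = 0.55 L mol⁻¹ min⁻¹)
    Z ⇌ Q.X, rate k3*(cs3 - [Q.X]) while solid is left; crystals form when [Q.X] > cs3 (cs3 = 13 mM, k3 = 0.30 min⁻¹)
    J ⇌ Q, rate k4*(cs4 - [Q]) while solid is left; crystals form when [Q] > cs4 (cs4 = 21 mM, k4 = 0.41 min⁻¹)
    E ⇌ X, rate k5*(cs5 - [X]) while solid is left; crystals form when [X] > cs5 (cs5 = 24 mM, k5 = 0.030 min⁻¹)

Take the first minutes. Into an empty solution J can deliver 8.61 mM min⁻¹ and E 0.720 mM min⁻¹, so Q fills up far faster and stands near its solubility, 21 mM, while X creeps up.

In the middle, X climbs towards the level where E's supply meets both consumers with G as charged, 10.5 mM, at a rate of 0.0686 min⁻¹. At 25 min I reckon X at 8.60 mM. J has to replace what that X removes, so: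

saturation ≈ 1 − 0.53 L mol⁻¹ min⁻¹ × 8.60 mM / 0.41 min⁻¹ = 98.9 %

Now you have the quantity to carry, the competing level C, the concentration of G at which X divides equally between Q and G, a selectivity factor with a unit:

C = 0.53 L mol⁻¹ min⁻¹ × 21 mM / 0.55 L mol⁻¹ min⁻¹ = 20.2 mM

Let P be Q.X and Z together, since crystals of Z are Q.X in another form. With Q held, P grows by C/G for each G lost, which sums to:

P = C · ln(G charged / G left)

Towards the end, with X held at that level, I reckon the 0.0600 M of E dissolved after about 2.47 h. Once X has reacted, P plus the G lost equals the E charged. Try P = 25.0 mM, half the J charged: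

G left = 15.0 mM, so P = 24.4 mM

Between the two lies P = 24.7 mM, or 49.4 % of J. Solid J lasts that far, since 29.0 mM can leave the solid with Q still full.

At 4.0 h I still expect 1.79 mM of X, so my y is 47.3 %. Tuesday's delivers the same X sooner, so I put it near 49.4 %. Sunday's doubles C and the others leave C as it stands, so I name Sunday's.

The forecast gives 47 %, 98.9 %, Sunday's and 48.5 %, holding “that X splits between Q and G roughly in proportion to their concentrations”. The simulation gives 46.8 %, 98.9 %, Sunday's with a gain of 11 percentage points, and 48.2 %.

The step of X with G may be called the main reason for the shortfall: the run without it reaches 77.4 % against 46.8 %. C measures that loss from what stood in the flask: with 30.9 % of the G left at 4.00 h, the rule gives 47.5 % of J. The neighbour flask charged with 0.030 M of G kept 21.3 % of it, so the same C gives 62.6 %, and that flask stood at 61.4 %, with J at 0 % and Q at 38.6 % of the J charged.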